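**Retrosynthetic overview** (labdane numbering of the target)
1. Target 29 ⇐ desilylation and diacetylation of diol 27 ⇐ B-alkyl Suzuki coupling (C12–C13) of the 9β-vinyl decalin 21 with (Z)-iodide 24; 7α-OH/8(17)-ene from a 7α,8α-epoxide; C11–C12 from the C9 ketone; C18 by ester-enolate methylation.
2. Key disconnection: ring A of keto ester 11 is cut at C1–C10 and C2–C3, giving the monocyclic α′-bromo enone acrylate 9 and the two-carbon enol ether 10, joined in one polarity-alternating radical [4+2] annulation.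
3. Enabling feature: in ring A the oxygenated C2 lies between C10 (quaternary, bonded to ring-B carbon C9) and C3–C4 (C4 carries the oxidised C19). With C9 as a ketone and C19 as an ester, C10 is an electrophilic α-keto radical site, C1=C2–O an electron-rich alkene and C3=C4 an acrylate, so each bond-forming event is polarity matched.
4. Ring order: ring B comes from (R)-carvone (supplies C5), ring A is closed in the key step, the side chain is attached last.

Key step: step 7

**Remarks**
- Assumption: tert-butyldimethyl(vinyloxy)silane 10 is bought as a catalogue reagent.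
- Locants and α/β in names follow the labdane numbering of the target (C17 on C8, C18 = 4α-CH3, C19 = 4β-CH2O, C20 on C10).
- C4 of 11–13 is an epimer mixture (no descriptor in the SMILES); both epimers converge in step 9. Step 16 is a side branch that makes the side-chain iodide.

**Route**

Step 1
Reactants: 1 (R)-(−)-carvone
Product: 3 (5R,6S)-2,6-dimethyl-5-(prop-1-en-2-yl)cyclohex-2-en-1-one, via lithium enolate 2 (not isolated)
Conditions: LiN(iPr)2, THF, −78 °C; then MeI, −78 → 0 °C
Reagents that add atoms: lithium diisopropylamide, [Li]N(C(C)C)C(C)C; iodomethane, IC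
Why: Kinetic α′-deprotonation of the cross-conjugated enone and SN2 methylation of the enolate (enolate alkylation) should put C20 on the future C10, trans to the isopropenyl group; this centre is made planar again in steps 6 and 7, so its configuration does not matter.

Step 2
Reactants: 3 (5R,6S)-2,6-dimethyl-5-(prop-1-en-2-yl)cyclohex-2-en-1-one
Product: 4 (5R,6S)-5-(3-chloroprop-1-en-2-yl)-2,6-dimethylcyclohex-2-en-1-one
Conditions: Ca(OCl)2, solid CO2, CH2Cl2/H2O, 0 °C
Reagents that add atoms: calcium hypochlorite, [Ca+2].[O-]Cl.[O-]Cl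
Why: Ene-type allylic chlorination by HOCl made in situ should occur only at the electron-rich 1,1-disubstituted alkene and leave the electron-poor enone alkene and both stereocentres untouched.

Step 3
Reactants: 4 (5R,6S)-5-(3-chloroprop-1-en-2-yl)-2,6-dimethylcyclohex-2-en-1-one
Product: 5 2-[(1R,2S)-2,4-dimethyl-3-oxocyclohex-4-en-1-yl]prop-2-enal
Conditions: Me3NO (anhydrous), NaI (cat.), DMSO, 25 °C
Reagents that add atoms: trimethylamine N-oxide, C[N+](C)(C)[O-]
Why: Ganem oxidation (SN2 O-alkylation of the amine oxide by the allylic halide, then elimination of trimethylamine) should give the 2-substituted acrolein under nearly neutral conditions.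

Step 4
Reactants: 5 2-[(1R,2S)-2,4-dimethyl-3-oxocyclohex-4-en-1-yl]prop-2-enal
Product: 6 2-[(1R,2S)-2,4-dimethyl-3-oxocyclohex-4-en-1-yl]prop-2-enoic acid
Conditions: NaClO2, NaH2PO4, 2-methylbut-2-ene, t-BuOH/H2O, 0 → 25 °C
Reagents that add atoms: sodium chlorite, [Na+].[O-]Cl=O
Why: Pinnick oxidation is selective for the aldehyde, the alkene scavenger intercepting HOCl before it can attack the two C=C bonds.

Step 5
Reactants: 6 2-[(1R,2S)-2,4-dimethyl-3-oxocyclohex-4-en-1-yl]prop-2-enoic acid
Product: 7 methyl 2-[(1R,2S)-2,4-dimethyl-3-oxocyclohex-4-en-1-yl]prop-2-enoate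
Conditions: MeI, K2CO3, DMF, 25 °C
Reagents that add atoms: iodomethane, IC
Why: SN2 O-alkylation of the carboxylate gives the acrylate ester that activates C3 as a radical acceptor and later becomes C19.

Step 6
Reactants: 7 methyl 2-[(1R,2S)-2,4-dimethyl-3-oxocyclohex-4-en-1-yl]prop-2-enoate
Product: 9 methyl 2-[(1S,2S)-2-bromo-2,4-dimethyl-3-oxocyclohex-4-en-1-yl]prop-2-enoate, via silyl dienol ether 8 (not isolated)
Conditions: Me3SiOTf, Et3N, CH2Cl2, 0 °C; then NBS, THF, −78 → 0 °C
Reagents that add atoms: trimethylsilyl trifluoromethanesulfonate, C[Si](C)(C)OS(=O)(=O)C(F)(F)F; N-bromosuccinimide, O=C1CCC(=O)N1Br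
Why: Soft α′-enolisation to the cross-conjugated silyl dienol ether avoids a strong base that would attack the acrylate, and bromination of its C10 terminus (α-halogenation of a silyl enol ether) gives the tertiary α′-bromoketone, whose C10 configuration is erased in step 7.

Step 7
Reactants: 9 methyl 2-[(1S,2S)-2-bromo-2,4-dimethyl-3-oxocyclohex-4-en-1-yl]prop-2-enoate; 10 tert-butyldimethyl(vinyloxy)silane
Product: 11 methyl 2α-[(tert-butyldimethylsilyl)oxy]-9-oxo-11,12,13,14,15,16,18-heptanorlabd-7-en-19-oate (C4 epimers)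
Conditions: 10 (10 equiv), Bu3SnH (1.3 equiv, syringe pump), Et3B (0.2 equiv)/air, PhMe, 0 → 25 °C
Reagents that add atoms: none
Why: Proposed new method: Bu3Sn• takes bromine from 9 to give the planar, electrophilic tertiary α-keto radical at C10, which adds to the electron-rich CH2 terminus of enol ether 10 (C1–C10 bond); the nucleophilic α-silyloxy radical so formed at C2 then attacks the β-carbon C3 of the 2-substituted acrylate (C2–C3 bond), and the α-ester radical at C4 ends the chain by taking hydrogen from Bu3SnH. The closest known reaction types are tin-hydride and atom-transfer radical annulations of α-halo carbonyl compounds with alkenes and the endo cyclisation of nucleophilic radicals onto 2-substituted acrylates; their union in a three-component polarity-alternating [4+2] annulation on an enone α′-radical has not been shown. Ring A is closed by a 6-endo-trig radical cyclisation through a chair-like transition state; ring B is already present. C10 is set in the intermolecular addition, 10 approaching anti to the pseudo-axial C5 substituent as electrophiles do with enolates of 6-substituted carvones, which puts the C10 methyl cis to C4 and leads to the trans-fused decalin; C2 is set in the ring closure, where OTBS takes the equatorial position to avoid a 1,3-diaxial contact with the C10 methyl, and C4 is left as an epimer mixture erased in step 9. The step needs chemoselectivity (each radical must take its polarity-matched partner before it is reduced), secured by the tenfold excess of 10, by the intramolecular second addition and by slow addition of Bu3SnH, and it needs 6-endo closure onto C3 in preference to 5-exo closure onto C4 or bridging attack on C7, secured by the ester on C4 and by the strain of the bicyclo[2.2.2]octane alternative.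

Step 8
Reactants: 11 methyl 2α-[(tert-butyldimethylsilyl)oxy]-9-oxo-11,12,13,14,15,16,18-heptanorlabd-7-en-19-oate (C4 epimers)
Product: 12 methyl 2α-[(tert-butyldimethylsilyl)oxy]-12,13,14,15,16,18-hexanorlabda-7,9(11)-dien-19-oate (C4 epimers)
Conditions: Ph3PCH3Br, KOtBu, PhMe, 80 °C
Reagents that add atoms: methyltriphenylphosphonium bromide, C[P+](c1ccccc1)(c1ccccc1)c1ccccc1.[Br-]
Why: Wittig methylenation with the ylide at elevated temperature should convert the hindered ketone, which cannot enolise towards C10, into the 7,9(11)-diene; epimerisation at C4 is harmless.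

Step 9
Reactants: 12 methyl 2α-[(tert-butyldimethylsilyl)oxy]-12,13,14,15,16,18-hexanorlabda-7,9(11)-dien-19-oate (C4 epimers)
Product: 14 methyl 2α-[(tert-butyldimethylsilyl)oxy]-12,13,14,15,16-pentanorlabda-7,9(11)-dien-19-oate, via lithium ester enolate 13 (not isolated)
Conditions: LiN(iPr)2, THF, −78 °C; then MeI, DMPU, −78 → 0 °C
Reagents that add atoms: lithium diisopropylamide, [Li]N(C(C)C)C(C)C; iodomethane, IC
Why: In this alkylation of the exocyclic ester enolate of a 10-methyl-trans-decalin, MeI should approach from the equatorial α-face, away from the axial C10 methyl, giving 4α-CH3 (C18) and the axial 4β-ester (C19) from both C4 epimers of 12.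

Step 10
Reactants: 14 methyl 2α-[(tert-butyldimethylsilyl)oxy]-12,13,14,15,16-pentanorlabda-7,9(11)-dien-19-oate
Product: 16 methyl 2α-[(tert-butyldimethylsilyl)oxy]-11-hydroxy-12,13,14,15,16-pentanorlabd-7-en-19-oate, via B-alkyl borane 15 (not isolated)
Conditions: 9-BBN, THF, 0 → 25 °C; then NaOH, H2O2, H2O, 0 °C
Reagents that add atoms: 9-borabicyclo[3.3.1]nonane, B1C2CCCC1CCC2; hydrogen peroxide, OO
Why: In this hydroboration–oxidation 9-BBN should add only to the 1,1-disubstituted terminus of the diene with boron on C11, delivering hydrogen to C9 from the α-face anti to the axial C10 methyl (9α-H).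

Step 11
Reactants: 16 methyl 2α-[(tert-butyldimethylsilyl)oxy]-11-hydroxy-12,13,14,15,16-pentanorlabd-7-en-19-oate
Product: 17 methyl 2α-[(tert-butyldimethylsilyl)oxy]-11-oxo-12,13,14,15,16-pentanorlabd-7-en-19-oate
Conditions: Dess–Martin periodinane, pyridine, CH2Cl2, 0 → 25 °C
Reagents that add atoms: none
Why: Buffered hypervalent-iodine oxidation of the primary alcohol should give the β,γ-unsaturated aldehyde without epimerising C9 or moving the 7-ene into conjugation.

Step 12
Reactants: 17 methyl 2α-[(tert-butyldimethylsilyl)oxy]-11-oxo-12,13,14,15,16-pentanorlabd-7-en-19-oate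
Product: 18 methyl 2α-[(tert-butyldimethylsilyl)oxy]-13,14,15,16-tetranorlabda-7,11-dien-19-oate
Conditions: Ph3PCH3Br, KN(SiMe3)2, THF, −78 → 0 °C
Reagents that add atoms: methyltriphenylphosphonium bromide, C[P+](c1ccccc1)(c1ccccc1)c1ccccc1.[Br-]
Why: Wittig methylenation of the aldehyde at low temperature is faster than α-deprotonation, so the 9β-vinyl group (C11=C12) should form with C9 intact.

Step 13
Reactants: 18 methyl 2α-[(tert-butyldimethylsilyl)oxy]-13,14,15,16-tetranorlabda-7,11-dien-19-oate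
Product: 19 methyl 2α-[(tert-butyldimethylsilyl)oxy]-7α,8α-epoxy-13,14,15,16-tetranorlabd-11-en-19-oate
Conditions: mCPBA, CH2Cl2, 0 °C
Reagents that add atoms: 3-chloroperbenzoic acid, OOC(=O)c1cccc(Cl)c1
Why: Prilezhaev epoxidation should select the trisubstituted 7-ene over the monosubstituted vinyl group and attack the α-face, the β-face being shielded by the axial C10 methyl and the 9β-vinyl group.

Step 14
Reactants: 19 methyl 2α-[(tert-butyldimethylsilyl)oxy]-7α,8α-epoxy-13,14,15,16-tetranorlabd-11-en-19-oate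
Product: 20 methyl 2α-[(tert-butyldimethylsilyl)oxy]-7α-hydroxy-13,14,15,16-tetranorlabda-8(17),11-dien-19-oate
Conditions: diethylaluminium 2,2,6,6-tetramethylpiperidide (from Et2AlCl and lithium 2,2,6,6-tetramethylpiperidide, itself from the amine and n-BuLi), PhMe, 0 → 25 °C
Reagents that add atoms: none
Why: Aluminium-amide epoxide-to-allylic-alcohol isomerisation (syn β-elimination through a cyclic transition state) should remove the least hindered β-hydrogen, on the C17 methyl, and break the C8–O bond, leaving the C7–O bond and hence the 7α configuration untouched.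

Step 15
Reactants: 20 methyl 2α-[(tert-butyldimethylsilyl)oxy]-7α-hydroxy-13,14,15,16-tetranorlabda-8(17),11-dien-19-oate
Product: 21 methyl 2α,7α-bis[(tert-butyldimethylsilyl)oxy]-13,14,15,16-tetranorlabda-8(17),11-dien-19-oate
Conditions: t-BuMe2SiOTf, 2,6-lutidine, CH2Cl2, 0 °C
Reagents that add atoms: tert-butyldimethylsilyl trifluoromethanesulfonate, CC(C)(C)[Si](C)(C)OS(=O)(=O)C(F)(F)F
Why: Silylation with the triflate protects the hindered axial allylic 7α-OH so that only the two primary hydroxyls are acetylated in step 19.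

Step 16
Reactants: 22 but-2-yn-1-ol
Product: 24 (Z)-3-iodobut-2-en-1-ol, via alkenylalanate 23 (not isolated)
Conditions: NaAlH2(OCH2CH2OCH3)2, THF, 0 → 25 °C; then I2, −78 → 0 °C
Reagents that add atoms: sodium bis(2-methoxyethoxy)aluminium dihydride, [Na+].[AlH2-](OCCOC)OCCOC; iodine, [I][I]
Why: Alkoxide-directed trans-hydroalumination places aluminium on C3 cis to the CH2O group in a five-membered alanate, and iodinolysis with retention should give the Z iodide.

Step 17
Reactants: 21 methyl 2α,7α-bis[(tert-butyldimethylsilyl)oxy]-13,14,15,16-tetranorlabda-8(17),11-dien-19-oate; 24 (Z)-3-iodobut-2-en-1-ol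
Product: 26 methyl 2α,7α-bis[(tert-butyldimethylsilyl)oxy]-15-hydroxylabda-8(17),13Z-dien-19-oate, via B-alkyl borane 25 (not isolated)
Conditions: 9-BBN, THF, 0 → 25 °C; then 24, PdCl2(dppf), AsPh3, Cs2CO3, DMF/H2O, 25 °C
Reagents that add atoms: 9-borabicyclo[3.3.1]nonane, B1C2CCCC1CCC2
Why: Hydroboration of the unhindered vinyl group (the 8(17)-methylidene is flanked by C7–OTBS and C9) followed by B-alkyl Suzuki–Miyaura coupling, which proceeds with retention at the alkenyl iodide, should form C12–C13 and fix the 13Z geometry.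

Step 18
Reactants: 26 methyl 2α,7α-bis[(tert-butyldimethylsilyl)oxy]-15-hydroxylabda-8(17),13Z-dien-19-oate
Product: 27 2α,7α-bis[(tert-butyldimethylsilyl)oxy]labda-8(17),13Z-diene-15,19-diol
Conditions: LiAlH4, Et2O, 0 → 25 °C
Reagents that add atoms: none
Why: Hydride reduction of the hindered axial methyl ester should give the C19 primary alcohol, silyl ethers and unconjugated alkenes being inert.

Step 19
Reactants: 27 2α,7α-bis[(tert-butyldimethylsilyl)oxy]labda-8(17),13Z-diene-15,19-diol
Product: 28 2α,7α-bis[(tert-butyldimethylsilyl)oxy]labda-8(17),13Z-diene-15,19-diyl diacetate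
Conditions: Ac2O, pyridine, DMAP (cat.), CH2Cl2, 25 °C
Reagents that add atoms: acetic anhydride, CC(=O)OC(C)=O
Why: Nucleophile-catalysed acylation should acetylate the only two free hydroxyls, at C15 and C19.

Step 20
Reactants: 28 2α,7α-bis[(tert-butyldimethylsilyl)oxy]labda-8(17),13Z-diene-15,19-diyl diacetate
Product: 29 2α,7α-dihydroxylabda-8(17),13Z-diene-15,19-diyl diacetate (target)
Conditions: HF·pyridine, pyridine/THF, 0 → 25 °C
Reagents that add atoms: none
Why: Buffered fluoride cleavage of the two secondary silyl ethers should free the 2α- and 7α-hydroxyls without hydrolysing or shifting the acetates or ionising the allylic alcohol.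

**Compound list**
1 | (R)-(−)-carvone, (5R)-2-methyl-5-(prop-1-en-2-yl)cyclohex-2-en-1-one | CC1=CC[C@@H](C(C)=C)CC1=O | starting material
2 | lithium α′-enolate of 1 (cross-conjugated dienolate) | CC1=CC[C@@H](C(C)=C)C=C1O[Li] | intermediate
3 | (5R,6S)-2,6-dimethyl-5-(prop-1-en-2-yl)cyclohex-2-en-1-one (methyl trans to isopropenyl) | CC1=CC[C@@H](C(C)=C)[C@H](C)C1=O | intermediate
4 | (5R,6S)-5-(3-chloroprop-1-en-2-yl)-2,6-dimethylcyclohex-2-en-1-one | CC1=CC[C@@H](C(=C)CCl)[C@H](C)C1=O | intermediate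
5 | 2-[(1R,2S)-2,4-dimethyl-3-oxocyclohex-4-en-1-yl]prop-2-enal | CC1=CC[C@@H](C(=C)C=O)[C@H](C)C1=O | intermediate
6 | 2-[(1R,2S)-2,4-dimethyl-3-oxocyclohex-4-en-1-yl]prop-2-enoic acid | CC1=CC[C@@H](C(=C)C(O)=O)[C@H](C)C1=O | intermediate
7 | methyl 2-[(1R,2S)-2,4-dimethyl-3-oxocyclohex-4-en-1-yl]prop-2-enoate | CC1=CC[C@@H](C(=C)C(=O)OC)[C@H](C)C1=O | intermediate
8 | methyl 2-[(1R)-2,4-dimethyl-3-(trimethylsilyloxy)cyclohexa-2,4-dien-1-yl]prop-2-enoate | CC1=CC[C@@H](C(=C)C(=O)OC)C(C)=C1O[Si](C)(C)C | intermediate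
9 | methyl 2-[(1S,2S)-2-bromo-2,4-dimethyl-3-oxocyclohex-4-en-1-yl]prop-2-enoate (Br trans to the acrylate-bearing carbon) | CC1=CC[C@@H](C(=C)C(=O)OC)[C@](C)(Br)C1=O | intermediate
10 | tert-butyldimethyl(vinyloxy)silane | C=CO[Si](C)(C)C(C)(C)C | starting material
11 | methyl 2α-[(tert-butyldimethylsilyl)oxy]-9-oxo-11,12,13,14,15,16,18-heptanorlabd-7-en-19-oate, C4 epimers; methyl (3S,4aS,8aS)-3-[(tert-butyldimethylsilyl)oxy]-4a,6-dimethyl-5-oxo-1,2,3,4,4a,5,8,8a-octahydronaphthalene-1-carboxylate (5α-H, 10β-CH3) | CC1=CC[C@H]2C(C(=O)OC)C[C@H](O[Si](C)(C)C(C)(C)C)C[C@]2(C)C1=O | intermediate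
12 | methyl 2α-[(tert-butyldimethylsilyl)oxy]-12,13,14,15,16,18-hexanorlabda-7,9(11)-dien-19-oate, C4 epimers | CC1=CC[C@H]2C(C(=O)OC)C[C@H](O[Si](C)(C)C(C)(C)C)C[C@]2(C)C1=C | intermediate
13 | lithium ester enolate of 12 (C4=C19 ketene acetal) | CC1=CC[C@H]2C(=C(OC)O[Li])C[C@H](O[Si](C)(C)C(C)(C)C)C[C@]2(C)C1=C | intermediate
14 | methyl 2α-[(tert-butyldimethylsilyl)oxy]-12,13,14,15,16-pentanorlabda-7,9(11)-dien-19-oate (4α-CH3, 4β-CO2CH3) | CC1=CC[C@H]2[C@@](C)(C(=O)OC)C[C@H](O[Si](C)(C)C(C)(C)C)C[C@]2(C)C1=C | intermediate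
15 | B-alkyl-9-BBN adduct of 14 (boron on C11, 9α-H) | CC1=CC[C@H]2[C@@](C)(C(=O)OC)C[C@H](O[Si](C)(C)C(C)(C)C)C[C@]2(C)[C@H]1CB3C4CCCC3CCC4 | intermediate
16 | methyl 2α-[(tert-butyldimethylsilyl)oxy]-11-hydroxy-12,13,14,15,16-pentanorlabd-7-en-19-oate (9α-H) | CC1=CC[C@H]2[C@@](C)(C(=O)OC)C[C@H](O[Si](C)(C)C(C)(C)C)C[C@]2(C)[C@H]1CO | intermediate
17 | methyl 2α-[(tert-butyldimethylsilyl)oxy]-11-oxo-12,13,14,15,16-pentanorlabd-7-en-19-oate | CC1=CC[C@H]2[C@@](C)(C(=O)OC)C[C@H](O[Si](C)(C)C(C)(C)C)C[C@]2(C)[C@H]1C=O | intermediate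
18 | methyl 2α-[(tert-butyldimethylsilyl)oxy]-13,14,15,16-tetranorlabda-7,11-dien-19-oate | CC1=CC[C@H]2[C@@](C)(C(=O)OC)C[C@H](O[Si](C)(C)C(C)(C)C)C[C@]2(C)[C@H]1C=C | intermediate
19 | methyl 2α-[(tert-butyldimethylsilyl)oxy]-7α,8α-epoxy-13,14,15,16-tetranorlabd-11-en-19-oate | C[C@]13O[C@@H]3C[C@H]2[C@@](C)(C(=O)OC)C[C@H](O[Si](C)(C)C(C)(C)C)C[C@]2(C)[C@H]1C=C | intermediate
20 | methyl 2α-[(tert-butyldimethylsilyl)oxy]-7α-hydroxy-13,14,15,16-tetranorlabda-8(17),11-dien-19-oate | C=C1[C@H](O)C[C@H]2[C@@](C)(C(=O)OC)C[C@H](O[Si](C)(C)C(C)(C)C)C[C@]2(C)[C@H]1C=C | intermediate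
21 | methyl 2α,7α-bis[(tert-butyldimethylsilyl)oxy]-13,14,15,16-tetranorlabda-8(17),11-dien-19-oate | C=C1[C@H](O[Si](C)(C)C(C)(C)C)C[C@H]2[C@@](C)(C(=O)OC)C[C@H](O[Si](C)(C)C(C)(C)C)C[C@]2(C)[C@H]1C=C | intermediate
22 | but-2-yn-1-ol | CC#CCO | starting material
23 | sodium 2,2-bis(2-methoxyethoxy)-3-methyl-1-oxa-2-aluminatacyclopent-3-ene (cyclic alkenylalanate) | CC1=CCO[Al-]1(OCCOC)OCCOC.[Na+] | intermediate
24 | (Z)-3-iodobut-2-en-1-ol | C/C(I)=C/CO | intermediate
25 | B-alkyl-9-BBN adduct of 21 (boron on C12) | C=C1[C@H](O[Si](C)(C)C(C)(C)C)C[C@H]2[C@@](C)(C(=O)OC)C[C@H](O[Si](C)(C)C(C)(C)C)C[C@]2(C)[C@H]1CCB3C4CCCC3CCC4 | intermediate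
26 | methyl 2α,7α-bis[(tert-butyldimethylsilyl)oxy]-15-hydroxylabda-8(17),13Z-dien-19-oate | C=C1[C@H](O[Si](C)(C)C(C)(C)C)C[C@H]2[C@@](C)(C(=O)OC)C[C@H](O[Si](C)(C)C(C)(C)C)C[C@]2(C)[C@H]1CC/C(C)=C\CO | intermediate
27 | 2α,7α-bis[(tert-butyldimethylsilyl)oxy]labda-8(17),13Z-diene-15,19-diol | C=C1[C@H](O[Si](C)(C)C(C)(C)C)C[C@H]2[C@@](C)(CO)C[C@H](O[Si](C)(C)C(C)(C)C)C[C@]2(C)[C@H]1CC/C(C)=C\CO | intermediate
28 | 2α,7α-bis[(tert-butyldimethylsilyl)oxy]labda-8(17),13Z-diene-15,19-diyl diacetate | C=C1[C@H](O[Si](C)(C)C(C)(C)C)C[C@H]2[C@@](C)(COC(C)=O)C[C@H](O[Si](C)(C)C(C)(C)C)C[C@]2(C)[C@H]1CC/C(C)=C\COC(C)=O | intermediate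
29 | 2α,7α-dihydroxylabda-8(17),13Z-diene-15,19-diyl diacetate (CNP0171158.2) | C=C1[C@H](O)C[C@H]2[C@@](C)(COC(C)=O)C[C@H](O)C[C@]2(C)[C@H]1CC/C(C)=C\COC(C)=O | target

**Step count and risks**

Total step count: 20. Longest linear sequence: 19 steps (steps 1–15 and 17–20, from 1); step 16 makes the side-chain iodide.

Steps most likely to fail:

Step 7 (proposed new method). It may fail by hydrogen transfer to the C10 radical before it meets the enol ether, by closure of the C2 radical onto C7 of the enone instead of C3, or by poor facial selectivity at C10. The fallback builds the same two bonds one after the other with known chemistry; it sets out from 7 and comes back at 11. LiN(SiMe3)2 (THF, −78 °C) gives the lithium α′-enolate F1, which is alkylated with allyl iodide trans to the C5 substituent to give methyl 2-[(1R,2S)-2,4-dimethyl-3-oxo-2-(prop-2-en-1-yl)cyclohex-4-en-1-yl]prop-2-enoate F2. Lemieux–Johnson cleavage (OsO4 cat., NaIO4, 2,6-lutidine, dioxane/H2O) of the monosubstituted alkene gives the keto aldehyde F3. SmI2 (THF, t-BuOH, −78 °C) then closes ring A by ketyl–olefin coupling of the aldehyde carbon C2 with the acrylate β-carbon C3, giving the 2α-hydroxy keto ester F4, and t-BuMe2SiOTf/2,6-lutidine gives 11.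

Step 17. It may fail by competing hydroboration of the 8(17)-methylidene group or by protodeboronation during the coupling. The fallback replaces boron by zirconium and zinc; it sets out from 21 and 24 and comes back at 26. Cp2Zr(H)Cl (THF, 25 °C) hydrozirconates only the monosubstituted vinyl group of 21 to the alkylzirconocene chloride F5, and ZnCl2 transmetalates it to the alkylzinc chloride F6. Iodide 24 is deprotonated with EtMgBr to its bromomagnesium alkoxide F7, and Negishi coupling of F6 with F7 (Pd(PPh3)4, THF) gives 26 after aqueous work-up.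

Step 14. It may fail by removal of the allylic C9–H in place of a C17 methyl hydrogen, which would give the conjugated 8-ene. The fallback runs the isomerisation before the vinyl group exists; it sets out from 16 and comes back at 20. mCPBA epoxidises 16 from the α-face to the epoxy alcohol F8. The same aluminium amide (excess), now facing a C9–H that is not allylic, gives the 7α,11-diol F9. TEMPO/PhI(OAc)2 oxidises only the primary C11 alcohol to the hydroxy aldehyde F10, and Wittig methylenation (Ph3PCH3Br, KN(SiMe3)2, excess) gives 20.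

**Further compounds**
F1 | step 7 | lithium α′-enolate of 7 | CC1=CC[C@@H](C(=C)C(=O)OC)C(C)=C1O[Li]
F2 | step 7 | methyl 2-[(1R,2S)-2,4-dimethyl-3-oxo-2-(prop-2-en-1-yl)cyclohex-4-en-1-yl]prop-2-enoate | CC1=CC[C@@H](C(=C)C(=O)OC)[C@](C)(CC=C)C1=O
F3 | step 7 | methyl 2-[(1R,2S)-2,4-dimethyl-3-oxo-2-(2-oxoethyl)cyclohex-4-en-1-yl]prop-2-enoate | CC1=CC[C@@H](C(=C)C(=O)OC)[C@](C)(CC=O)C1=O
F4 | step 7 | methyl 2α-hydroxy-9-oxo-11,12,13,14,15,16,18-heptanorlabd-7-en-19-oate (C4 epimers) | CC1=CC[C@H]2C(C(=O)OC)C[C@H](O)C[C@]2(C)C1=O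
F5 | step 17 | alkylzirconocene chloride from 21 (zirconium on C12) | C=C1[C@H](O[Si](C)(C)C(C)(C)C)C[C@H]2[C@@](C)(C(=O)OC)C[C@H](O[Si](C)(C)C(C)(C)C)C[C@]2(C)[C@H]1CC[Zr](Cl)(C1C=CC=C1)C1C=CC=C1
F6 | step 17 | alkylzinc chloride from F5 (zinc on C12) | C=C1[C@H](O[Si](C)(C)C(C)(C)C)C[C@H]2[C@@](C)(C(=O)OC)C[C@H](O[Si](C)(C)C(C)(C)C)C[C@]2(C)[C@H]1CC[Zn]Cl
F7 | step 17 | bromomagnesium (Z)-3-iodobut-2-en-1-olate | C/C(I)=C/CO[Mg]Br
F8 | step 14 | methyl 2α-[(tert-butyldimethylsilyl)oxy]-7α,8α-epoxy-11-hydroxy-12,13,14,15,16-pentanorlabdan-19-oate | C[C@]13O[C@@H]3C[C@H]2[C@@](C)(C(=O)OC)C[C@H](O[Si](C)(C)C(C)(C)C)C[C@]2(C)[C@H]1CO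
F9 | step 14 | methyl 2α-[(tert-butyldimethylsilyl)oxy]-7α,11-dihydroxy-12,13,14,15,16-pentanorlabd-8(17)-en-19-oate | C=C1[C@H](O)C[C@H]2[C@@](C)(C(=O)OC)C[C@H](O[Si](C)(C)C(C)(C)C)C[C@]2(C)[C@H]1CO
F10 | step 14 | methyl 2α-[(tert-butyldimethylsilyl)oxy]-7α-hydroxy-11-oxo-12,13,14,15,16-pentanorlabd-8(17)-en-19-oate | C=C1[C@H](O)C[C@H]2[C@@](C)(C(=O)OC)C[C@H](O[Si](C)(C)C(C)(C)C)C[C@]2(C)[C@H]1C=O
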